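The route rests on disconnecting the C5–C6 bond, which joins the gem-dimethyl carbon C5 of ring B to the spiro carbon C6 shared with ring A. The key step exploits the fact that this bond between two quaternary carbons is flanked by the C3=C4 bromoalkene and the C1=C15 methylene: one acid-triggered cation–olefin closure of a C5 bromoallyl cation onto C6 forms the bond, ring B, the C6 stereocentre and the methylene at once. Its precursor is an open-chain tertiary allylic alcohol at C5 with a cis C3=C4(Br) alkene, tethered through C2 to the tetrasubstituted C1=C6 alkene of a limonene-derived bromochlorinated ring A.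

Key step: step 6

Numbering: the spiro[5.5]undecane numbering of the target is used for its atoms throughout (C6 spiro; ring B C1–C5, with C15 the methylene carbon on C1; ring A C7–C11).
Assumption: the cyclohexylidene double bond made in step 2 forms as an E/Z mixture and is carried as such up to step 6, because both isomers give the same tertiary cation at C1; the SMILES of these compounds carry no descriptor for it.

Step 1
Reactants: 1 (R)-(+)-limonene
Product: 2 (1S,2S,4R)-2-bromo-1-chloro-1-methyl-4-(prop-1-en-2-yl)cyclohexane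
Conditions: NBS (1.05 equiv), Et4NCl (3 equiv), CH2Cl2, −40 → 0 °C
Reagents that add atoms: N-bromosuccinimide, O=C1CCC(=O)N1Br; tetraethylammonium chloride, CC[N+](CC)(CC)CC.[Cl-]
Why: Anti bromochlorination through a bromonium ion: the electron-rich trisubstituted ring alkene should react ahead of the isopropenyl group, and trans-diaxial (Fürst–Plattner) opening by chloride at the tertiary carbon of the half-chair with equatorial isopropenyl puts Cl on C1 cis and Br on C2 trans to the isopropenyl group, which sets both new centres as (1S,2S).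

Step 2
Reactants: 2 (1S,2S,4R)-2-bromo-1-chloro-1-methyl-4-(prop-1-en-2-yl)cyclohexane
Product: 3 (3S,4S)-3-bromo-1-(1-bromopropan-2-ylidene)-4-chloro-4-methylcyclohexane (E/Z mixture)
Conditions: NBS (1.0 equiv), AIBN (5 mol%), PhCF3, visible light, 75 °C
Reagents that add atoms: N-bromosuccinimide, O=C1CCC(=O)N1Br
Why: Wohl–Ziegler bromination: the bromine atom should abstract the weakest C–H, the tertiary allylic hydrogen on the ring carbon that carries the isopropenyl group, and the delocalised radical takes bromine at its primary terminus to give the more substituted alkene, as in the conversion of β-pinene into myrtenyl bromide; the former limonene stereocentre is erased on purpose and the two halogen-bearing centres are not touched.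

Step 3
Reactants: 3 (3S,4S)-3-bromo-1-(1-bromopropan-2-ylidene)-4-chloro-4-methylcyclohexane; 4 2-methylbut-3-yn-2-ol
Product: 5 6-[(3S,4S)-3-bromo-4-chloro-4-methylcyclohexylidene]-2-methylhept-3-yn-2-ol
Conditions: CuI (20 mol%), K2CO3 (1.5 equiv), DMF, rt
Reagents that add atoms: none
Why: Copper-acetylide allylic substitution (Cu-catalysed coupling of a terminal alkyne with an allylic halide) at the primary CH2Br carbon, the fully substituted far end of the allyl unit being closed to attack, under carbonate conditions too mild to eliminate HBr from ring A.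

Step 4
Reactants: 5 6-[(3S,4S)-3-bromo-4-chloro-4-methylcyclohexylidene]-2-methylhept-3-yn-2-ol
Product: 6 (3E)-6-[(3S,4S)-3-bromo-4-chloro-4-methylcyclohexylidene]-2-methyl-3-(tributylstannyl)hept-3-en-2-ol
Conditions: Bu3SnH (1.5 equiv), Mo(CO)3(CNt-Bu)3 (5 mol%), hydroquinone (10 mol%), THF, 55 °C
Reagents that add atoms: tributyltin hydride, CCCC[SnH](CCCC)CCCC
Why: Molybdenum–isonitrile-catalysed syn-hydrostannation of a propargylic alcohol, which should place tin on the alkyne carbon next to the carbinol and hydrogen cis to it, so that C2 and C5 end up cis across the new C3=C4 bond; hydroquinone keeps stannyl radicals from reducing the ring A halides.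

Step 5
Reactants: 6 (3E)-6-[(3S,4S)-3-bromo-4-chloro-4-methylcyclohexylidene]-2-methyl-3-(tributylstannyl)hept-3-en-2-ol
Product: 7 (3E)-3-bromo-6-[(3S,4S)-3-bromo-4-chloro-4-methylcyclohexylidene]-2-methylhept-3-en-2-ol
Conditions: NBS (1.05 equiv), CH2Cl2, −78 °C
Reagents that add atoms: N-bromosuccinimide, O=C1CCC(=O)N1Br
Why: Electrophilic ipso-bromodestannylation with retention of the alkene geometry; at −78 °C the alkenylstannane should be far more reactive towards NBS than the tetrasubstituted alkene.

Step 6
Reactants: 7 (3E)-3-bromo-6-[(3S,4S)-3-bromo-4-chloro-4-methylcyclohexylidene]-2-methylhept-3-en-2-ol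
Product: 8 (6S,9S,10S)-4,10-dibromo-9-chloro-5,5,9-trimethyl-1-methylidenespiro[5.5]undec-3-ene
Conditions: Bi(OTf)3 (5 mol%), 4 Å molecular sieves, CH2Cl2, −40 → 0 °C; Et3N quench
Reagents that add atoms: none
Why: Bi(OTf)3 ionises the tertiary allylic C5–OH to a 2-bromoallyl cation (termini C5 and C3, bromine on the central C4) whose C5 end, held cis to C2, is attacked by C6 of the tetrasubstituted C1=C6 alkene, and the tertiary C1 cation then loses a C15 proton, which gives the 1,4-diene and returns the acid. The closest known reaction type is the allyl-cation-initiated cation–olefin cyclisation (neryl-to-terpinyl and bisabolyl-to-chamigrenyl closures); the vinylic bromine on the initiating cation is the untested element. Ring B closes 6-endo-trig at C1=C6 through a half-chair in which C6 reaches C5 above the allyl plane, whereas the five-membered alternative (C5 to C1) would need the new bond in the nodal plane of the allyl cation. The one new stereocentre, C6, is set by the face of the alkene that C5 takes, and this is governed by the chair of ring A with its fixed (9S,10S) centres. The step needs C5 on the face cis to the C10 bromine (6S): in the chair with equatorial Br and Cl the bulky C5 end enters equatorially while C1 turns axial against hydrogens only, whereas entry on the other face, from the chair with axial halogens, drives C1 and C15 under the axial C10 bromine and leads to the less stable spiro epimer. It further needs proton loss from C15 and not from C2 and ionisation of the allylic alcohol ahead of the C9 chloride; low temperature, a catalytic acid and an early quench are meant to keep the first kinetic, and the vicinal bromine that deactivates C9 secures the second.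

Step 7
Reactants: 8 (6S,9S,10S)-4,10-dibromo-9-chloro-5,5,9-trimethyl-1-methylidenespiro[5.5]undec-3-ene
Product: 10 (6S,9S,10S)-4,10-dibromo-9-chloro-5,5,9-trimethyl-1-methylidenespiro[5.5]undec-3-en-2-one, via C2-epimeric allylic alcohols 9 (not isolated)
Conditions: SeO2 (0.5 equiv), t-BuOOH (3 equiv), CH2Cl2, 0 °C → rt; aqueous work-up; then Dess–Martin periodinane (1.5 equiv), pyridine, CH2Cl2, 0 °C
Reagents that add atoms: selenium dioxide, O=[Se]=O; tert-butyl hydroperoxide, CC(C)(C)OO
Why: Riley allylic oxidation (ene reaction of SeO2 at the C1=C15 methylene with a C2–H, then a [2,3]-shift that returns oxygen to C2 and the double bond to C1=C15), C2 carrying the only allylic hydrogens of 8, followed by Dess–Martin oxidation, which merges both C2 epimers in one dienone.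

Step 8
Reactants: 10 (6S,9S,10S)-4,10-dibromo-9-chloro-5,5,9-trimethyl-1-methylidenespiro[5.5]undec-3-en-2-one
Product: 11 (2R,6S,9S,10S)-4,10-dibromo-9-chloro-5,5,9-trimethyl-1-methylidenespiro[5.5]undec-3-en-2-ol
Conditions: (S)-2-methyl-CBS-oxazaborolidine (0.3 equiv), catecholborane (1.5 equiv), toluene, −78 °C; then MeOH, aqueous pH 9 buffer
Reagents that add atoms: none
Why: Corey–Bakshi–Shibata reduction: 1,2-hydride delivery to the cross-conjugated ketone, in which the branched C1 side (exocyclic methylene in the carbonyl plane, spiro carbon behind it) should act as the large group and the C3–H side as the small one, so that the (S)-catalyst gives the (2R)-alcohol; the low temperature keeps catecholborane from conjugate reduction.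

Compound list
1 | (R)-(+)-limonene | CC1=CC[C@@H](CC1)C(C)=C | starting material
2 | (1S,2S,4R)-2-bromo-1-chloro-1-methyl-4-(prop-1-en-2-yl)cyclohexane | CC(=C)[C@@H]1CC[C@](C)(Cl)[C@@H](Br)C1 | intermediate
3 | (3S,4S)-3-bromo-1-(1-bromopropan-2-ylidene)-4-chloro-4-methylcyclohexane, E/Z mixture | CC(CBr)=C1CC[C@](C)(Cl)[C@@H](Br)C1 | intermediate
4 | 2-methylbut-3-yn-2-ol | CC(C)(O)C#C | starting material
5 | 6-[(3S,4S)-3-bromo-4-chloro-4-methylcyclohexylidene]-2-methylhept-3-yn-2-ol, E/Z mixture | CC(=C1CC[C@](C)(Cl)[C@@H](Br)C1)CC#CC(C)(C)O | intermediate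
6 | (3E)-6-[(3S,4S)-3-bromo-4-chloro-4-methylcyclohexylidene]-2-methyl-3-(tributylstannyl)hept-3-en-2-ol, E/Z mixture at the cyclohexylidene | CC(=C1CC[C@](C)(Cl)[C@@H](Br)C1)C/C=C(\C(C)(C)O)[Sn](CCCC)(CCCC)CCCC | intermediate
7 | (3E)-3-bromo-6-[(3S,4S)-3-bromo-4-chloro-4-methylcyclohexylidene]-2-methylhept-3-en-2-ol, E/Z mixture at the cyclohexylidene | CC(=C1CC[C@](C)(Cl)[C@@H](Br)C1)C/C=C(Br)\C(C)(C)O | intermediate
8 | (6S,9S,10S)-4,10-dibromo-9-chloro-5,5,9-trimethyl-1-methylidenespiro[5.5]undec-3-ene | C=C1CC=C(Br)C(C)(C)[C@]12CC[C@](C)(Cl)[C@@H](Br)C2 | intermediate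
9 | (6S,9S,10S)-4,10-dibromo-9-chloro-5,5,9-trimethyl-1-methylidenespiro[5.5]undec-3-en-2-ol, mixture of C2 epimers | C=C1C(O)C=C(Br)C(C)(C)[C@]12CC[C@](C)(Cl)[C@@H](Br)C2 | intermediate
10 | (6S,9S,10S)-4,10-dibromo-9-chloro-5,5,9-trimethyl-1-methylidenespiro[5.5]undec-3-en-2-one | C=C1C(=O)C=C(Br)C(C)(C)[C@]12CC[C@](C)(Cl)[C@@H](Br)C2 | intermediate
11 | (2R,6S,9S,10S)-4,10-dibromo-9-chloro-5,5,9-trimethyl-1-methylidenespiro[5.5]undec-3-en-2-ol | C=C1[C@H](O)C=C(Br)C(C)(C)[C@]12CC[C@](C)(Cl)[C@@H](Br)C2 | target

Total step count: 8. Longest linear sequence: 8 steps, from 1 to 11.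

Steps most likely to fail

Step 6 (key step). What may go wrong: after ionisation the bromoallyl cation may lose a proton from a C5 methyl (dehydration to a 2-bromo-1,3-diene) and not close the ring, the closure may take the other face of C6, or the C1 cation may shed a C2 proton and end as a conjugated endocyclic diene. Fallback, from 3 back to 8: the bromine is taken off the initiating cation and put in after ring closure. The lithium dianion of 3-hydroxy-3-methylbutan-2-one (LiN(i-Pr)2, THF, −78 °C) is alkylated at carbon by 3 to give the ketol 6-[(3S,4S)-3-bromo-4-chloro-4-methylcyclohexylidene]-2-hydroxy-2-methylheptan-3-one F1. NaBH4 in MeOH reduces it to the diol 6-[(3S,4S)-3-bromo-4-chloro-4-methylcyclohexylidene]-2-methylheptane-2,3-diol F2. MsCl and Et3N at 0 °C sulfonylate only the secondary hydroxyl to give the mesylate 6-[(3S,4S)-3-bromo-4-chloro-4-methylcyclohexylidene]-2-hydroxy-2-methylheptan-3-yl methanesulfonate F3, and K2CO3 in MeOH closes it to the epoxide 3-{3-[(3S,4S)-3-bromo-4-chloro-4-methylcyclohexylidene]butyl}-2,2-dimethyloxirane F4. BF3·OEt2 in CH2Cl2 at −78 °C then starts an epoxide-initiated cation–olefin cyclisation (C5 to C6, proton loss from C15) that should give the spiro alcohol (6S,9S,10S)-10-bromo-9-chloro-5,5,9-trimethyl-1-methylidenespiro[5.5]undecan-4-ol F5. Dess–Martin periodinane oxidises it to the ketone (6S,9S,10S)-10-bromo-9-chloro-5,5,9-trimethyl-1-methylidenespiro[5.5]undecan-4-one F6, which can enolise only towards C3 and is converted into the vinyl bromide 8 with (PhO)3P, Br2 and Et3N (CH2Cl2, −60 °C to rt). This answers failure of the bromoallyl cation to close; the facial question at C6 remains.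

Step 2. What may go wrong: the bromine atom may abstract a methyl hydrogen, or NBS may react by an ionic ene-type pathway, both of which give the unrearranged 2-(bromomethyl)allyl isomer, and the electron-rich product may be brominated further. Fallback, from 2 back to 3: the double-bond shift is separated from the C–Br bond formation. Hydrogen-atom-transfer isomerisation (Co(salen)Cl with salen = N,N′-bis(3,5-di-tert-butylsalicylidene)cyclohexane-1,2-diamine dianion, PhSiH3, benzene, rt) should move the isopropenyl double bond into the tetrasubstituted position and give (3S,4S)-3-bromo-4-chloro-4-methyl-1-(propan-2-ylidene)cyclohexane F7. Its singlet-oxygen ene reaction (O2, tetraphenylporphyrin, visible light, CH2Cl2, 0 °C) takes a methyl hydrogen and gives the tertiary allylic hydroperoxide (3S,4S)-3-bromo-4-chloro-4-methyl-1-(prop-1-en-2-yl)cyclohexyl hydroperoxide F8. PPh3 reduces this in the same flask to (3S,4S)-3-bromo-4-chloro-4-methyl-1-(prop-1-en-2-yl)cyclohexan-1-ol F9, and PBr3 in Et2O at 0 °C then gives 3 by SN2′ displacement.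

Step 4. What may go wrong: tin may be delivered to the alkyne carbon remote from the crowded carbinol, or stannyl radicals formed at 55 °C may strip halogen from ring A. Fallback, from 3 back to 6: conjugation to an ester, not the carbinol, steers the tin. Coupling of 3 with methyl propiolate (CuI, K2CO3, DMF, rt) gives methyl 5-[(3S,4S)-3-bromo-4-chloro-4-methylcyclohexylidene]hex-2-ynoate F10. Pd(PPh3)4-catalysed syn-hydrostannation with Bu3SnH (THF, 0 °C), which places tin next to the ester carbonyl, gives methyl (2E)-5-[(3S,4S)-3-bromo-4-chloro-4-methylcyclohexylidene]-2-(tributylstannyl)hex-2-enoate F11. MeMgBr (3 equiv, THF, −78 to 0 °C) then converts the ester into the dimethylcarbinol and gives 6.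

Further compounds
F1 | step 6 | 6-[(3S,4S)-3-bromo-4-chloro-4-methylcyclohexylidene]-2-hydroxy-2-methylheptan-3-one | CC(=C1CC[C@](C)(Cl)[C@@H](Br)C1)CCC(=O)C(C)(C)O
F2 | step 6 | 6-[(3S,4S)-3-bromo-4-chloro-4-methylcyclohexylidene]-2-methylheptane-2,3-diol | CC(=C1CC[C@](C)(Cl)[C@@H](Br)C1)CCC(O)C(C)(C)O
F3 | step 6 | 6-[(3S,4S)-3-bromo-4-chloro-4-methylcyclohexylidene]-2-hydroxy-2-methylheptan-3-yl methanesulfonate | CC(=C1CC[C@](C)(Cl)[C@@H](Br)C1)CCC(OS(C)(=O)=O)C(C)(C)O
F4 | step 6 | 3-{3-[(3S,4S)-3-bromo-4-chloro-4-methylcyclohexylidene]butyl}-2,2-dimethyloxirane | CC(=C1CC[C@](C)(Cl)[C@@H](Br)C1)CCC2OC2(C)C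
F5 | step 6 | (6S,9S,10S)-10-bromo-9-chloro-5,5,9-trimethyl-1-methylidenespiro[5.5]undecan-4-ol | C=C1CCC(O)C(C)(C)[C@]12CC[C@](C)(Cl)[C@@H](Br)C2
F6 | step 6 | (6S,9S,10S)-10-bromo-9-chloro-5,5,9-trimethyl-1-methylidenespiro[5.5]undecan-4-one | C=C1CCC(=O)C(C)(C)[C@]12CC[C@](C)(Cl)[C@@H](Br)C2
F7 | step 2 | (3S,4S)-3-bromo-4-chloro-4-methyl-1-(propan-2-ylidene)cyclohexane | CC(C)=C1CC[C@](C)(Cl)[C@@H](Br)C1
F8 | step 2 | (3S,4S)-3-bromo-4-chloro-4-methyl-1-(prop-1-en-2-yl)cyclohexyl hydroperoxide | CC(=C)C1(OO)CC[C@](C)(Cl)[C@@H](Br)C1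
F9 | step 2 | (3S,4S)-3-bromo-4-chloro-4-methyl-1-(prop-1-en-2-yl)cyclohexan-1-ol | CC(=C)C1(O)CC[C@](C)(Cl)[C@@H](Br)C1
F10 | step 4 | methyl 5-[(3S,4S)-3-bromo-4-chloro-4-methylcyclohexylidene]hex-2-ynoate | CC(=C1CC[C@](C)(Cl)[C@@H](Br)C1)CC#CC(=O)OC
F11 | step 4 | methyl (2E)-5-[(3S,4S)-3-bromo-4-chloro-4-methylcyclohexylidene]-2-(tributylstannyl)hex-2-enoate | CC(=C1CC[C@](C)(Cl)[C@@H](Br)C1)C/C=C(\C(=O)OC)[Sn](CCCC)(CCCC)CCCC
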